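In molar units, not percent, the last readings of the runs line up, so I first ask which given numbers the flask's answers hang on.

| flask | free monomer | initiator | remark | time |
|---|---|---|---|---|
| Wednesday's | 0.025 M | 0.2 mol% | run made earlier |  |
| Friday's | 0.10 M | 0.2 mol% | run made earlier |  |
| Tuesday's | 0.050 M | 0.3 mol% | run made earlier |  |
| flask | 0.050 M | 0.2 mol% |  | 8.0 min |

| run | time / min | monomer in chains / % | free monomer / % |
|---|---|---|---|
| Wednesday's | 0.417 | 1.0 | 97.5 |
| Wednesday's | 0.667 | 2.5 | 97.0 |
| Wednesday's | 1.33 | 5.8 | 93.6 |
| Wednesday's | 2.50 | 10.7 | 90.4 |
| Wednesday's | 5.00 | 12.8 | 89.5 |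
| Friday's | 1.00 | 63.0 | 38.4 |
| Friday's | 2.00 | 74.5 | 24.5 |
| Friday's | 3.00 | 78.4 | 23.5 |
| Friday's | 4.00 | 78.6 | 21.4 |
| Friday's | 5.00 | 78.5 | 20.3 |
| Tuesday's | 0.417 | 18.8 | 81.4 |
| Tuesday's | 1.33 | 44.7 | 54.6 |
| Tuesday's | 2.00 | 52.7 | 49.0 |
| Tuesday's | 3.00 | 55.0 | 44.5 |
| Tuesday's | 5.00 | 56.9 | 42.5 |

(readings scatter by 1 percentage point)

- the average divides the monomer in chains by the number of chains begun, living and dead together
- the numbers in the tables scatter with a standard deviation of 1 percentage point
- the earlier runs do not show the number of chains; that part of a forecast is a guess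

* average number of monomer units in a chain (chains begun, living or dead) at 8.0 min
* part of the free monomer that has reacted at 8.0 min

Time first: Tuesday's free monomer goes from 44.5% to 42.5% between 3.00 min and 5.00 min, and the flask's 8.0 min lies past both. Initiator next: Friday's run, with 0.10 M of free monomer and 0.2 mol% of initiator, has its last reading at 0.0203 M, and Tuesday's, with 0.050 M and 0.3 mol%, at 0.0213 M. Both settings differ between these runs, so the gap, worth 1.9 percentage points of the flask's reacted part, cannot be put down to the loading. The loading does enter the chain length, which is reacted monomer over chains begun.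

The number to know well is the floor M_f, the free monomer concentration at which a run stops: the equilibrium monomer concentration, thermodynamic rather than kinetic control. The mean of the last readings gives 0.0213 M. My reckoning for the flask: one minus M_f over the charge gives 57.4%, and if each initiator begins one chain, a guess, the average is 287.

The forecast says 57% and 290, on the grounds: “This points to a propagation–depropagation equilibrium”.

The flask gives 57.1% and 297.

    free monomer + initiator → living end + monomer in chains (k = 4.70 M⁻¹ s⁻¹)
    monomer in chains + living end → free monomer + living end, rate k2*[living end] as long as [monomer in chains] is above zero (k = 3.00 s⁻¹)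
    free monomer + initiator → spent initiator (k = 0.190 M⁻¹ s⁻¹)
    free monomer + living end → monomer in chains + living end, rate k4*[living end]*[free monomer] (k = 140 M⁻¹ s⁻¹)

In the flask, monomer in chains is made 1.10 times as fast as it is used up at 3.33 min, and 1.00 times at 8.00 min. Free monomer in the flask then stands at 42.9% of the charge, or 0.0215 M, the flask's own M_f. A reckoning from M_f fails with 0.05 mol% of initiator: that neighbour flask still holds 54.4% free monomer at 8.0 min, above the M_f read from the runs, with 45.6% reacted and an average of 950.

The earlier runs and the new flask were generated by integration on assumed constants.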